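**Retrosynthetic overview**
1. GA55 (5) ⇒ hydroxy ketone 4: the C3 carbinol is made last, by α-face hydride delivery steered by the axial 1β-oxygen.
2. 4 ⇒ boryl ketone 3 ⇒ enone 2: the C1–O bond is traced back to a C1–B bond from copper-catalysed boryl conjugate addition on the β face (key step, used in place of the textbook enone epoxidation and reductive epoxide opening).
3. 2 ⇒ gibberellic acid 1 by allylic oxidation; every step runs on the free acid, without protecting groups.
4. Ring order: no ring is built. Rings A, B, C, D and the 19,10-lactone come intact from 1 with seven stereocentres untouched; only C1 (new) and C3 (erased, then re-set) are made.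

Assumption: gibberellic acid (GA3), a bulk fermentation product stocked by the major catalogue suppliers, counts as a commercially available starting material.

**Route**

Step 1
Reactants: 1 gibberellic acid (GA3; 3β,13-dihydroxy-1,16-diene, 19,10-lactone on the α face, C7 carboxylic acid, natural enantiomer)
Product: 2 enone acid (3-dehydro-GA3: C3 ketone conjugated with C1=C2, otherwise as 1)
Conditions: activated MnO2 (20 equiv), acetone, rt, 16 h; filter, wash cake with acetone/1% AcOH
Reagents that add atoms: none
Why: Chemoselective MnO2 oxidation of an allylic alcohol, a standard oxidation of the GA3 ring A allylic alcohol: only the secondary allylic 3-OH carries an oxidisable C–H (the 13-OH is tertiary), so C3 is deliberately flattened to the 1-en-3-one and no new stereocentre arises.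

Step 2
Reactants: 2 enone acid
Product: 3 boryl ketone (1β-(4,4,5,5-tetramethyl-1,3,2-dioxaborolan-2-yl)-3-oxo acid; C1–B axial, cis to the C18 methyl and anti to the lactone oxygen on C10)
Conditions: NaOtBu (1.15 equiv), CuCl (5 mol%), bis[2-(diphenylphosphino)phenyl] ether (5 mol%), B2pin2 (1.3 equiv), MeOH (4 equiv), THF, 0 °C to rt, 3 h; then 1 M HCl to pH 3
Reagents that add atoms: bis(pinacolato)diboron, CC1(C)OB(OC1(C)C)B2OC(C)(C)C(C)(C)O2
Why: Copper-catalysed boryl conjugate addition (β-borylation of an enone): the monovalent copper boryl species adds Bpin to the β-carbon C1 axially from the open β face, anti to the α-oriented C10–O lactone bridge that blocks the other face, and MeOH protonates the copper enolate at C2, which sets the C1 stereocentre with boron β while one equivalent of base simply holds the acid as its carboxylate.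

Step 3
Reactants: 3 boryl ketone
Product: 4 hydroxy ketone (1β-hydroxy-3-oxo acid, 3-dehydro-GA55)
Conditions: NaBO3·4H2O (4 equiv), THF/H2O 1:1, 0 °C to rt, 2 h; then 1 M HCl to pH 3
Reagents that add atoms: sodium perborate tetrahydrate NaBO3·4H2O, [Na+].[Na+].O[B-]1(O)OO[B-](O)(O)OO1 (supplies the C1 oxygen)
Why: Stereoretentive oxidation of a secondary alkylboronate (1,2-shift of C1 from boron to peroxide oxygen) under the mild perborate conditions routinely used for β-boryl ketones, so C1–B becomes C1–OH with the β configuration kept and the peroxo-boronate rearranges faster than it can fragment or the aldol product can cleave.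

Step 4
Reactants: 4 hydroxy ketone
Product: 5 GA55 (1β,3β,13-trihydroxy 19,10-lactone 7-oic acid)
Conditions: K[(sec-Bu)3BH] (4.5 equiv, 1 M in THF), THF, −78 °C, 2 h; then AcOH, −78 °C to rt
Reagents that add atoms: none
Why: Diastereoselective ketone reduction under steric approach control: the bulky trialkylborohydride cannot use the axial β trajectory, which is closed by the 1,3-diaxial 1β-alkoxide and 5β-H, so hydride arrives equatorially from the α side and gives the axial 3β-alcohol cis to the 1β-OH (the sense expected for a 3-oxo-gibberellin with a bulky hydride), while the hindered lactone and the carboxylate are inert at −78 °C.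

**Compound list**
1 | gibberellic acid (GA3), 3β,13-dihydroxy-1,16-diene 19,10-lactone 7-oic acid | C=C1C[C@]23C[C@@]1(O)CC[C@H]2[C@@]12OC(=O)[C@@](C)([C@H]1[C@@H]3C(=O)O)[C@@H](O)C=C2 | starting material
2 | enone acid (3-dehydro-GA3), 13-hydroxy-3-oxo-1,16-diene 19,10-lactone 7-oic acid | C=C1C[C@]23C[C@@]1(O)CC[C@H]2[C@@]12OC(=O)[C@@](C)([C@H]1[C@@H]3C(=O)O)C(=O)C=C2 | intermediate
3 | boryl ketone, 1β-(pinacolatoboryl)-13-hydroxy-3-oxo-16-ene 19,10-lactone 7-oic acid | C=C1C[C@]23C[C@@]1(O)CC[C@H]2[C@@]12OC(=O)[C@@](C)([C@H]1[C@@H]3C(=O)O)C(=O)C[C@H]2B4OC(C)(C)C(C)(C)O4 | intermediate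
4 | hydroxy ketone, 1β,13-dihydroxy-3-oxo-16-ene 19,10-lactone 7-oic acid | C=C1C[C@]23C[C@@]1(O)CC[C@H]2[C@@]12OC(=O)[C@@](C)([C@H]1[C@@H]3C(=O)O)C(=O)C[C@H]2O | intermediate
5 | GA55, 1β,3β,13-trihydroxy-16-ene 19,10-lactone 7-oic acid | C=C1C[C@]23C[C@@]1(O)CC[C@H]2[C@@]12OC(=O)[C@@](C)([C@H]1[C@@H]3C(=O)O)[C@@H](O)C[C@H]2O | target

**Totals**
Total step count: 4. Longest linear sequence: 4 steps (1 → 2 → 3 → 4 → 5).

**Three steps most likely to fail, with fallbacks**

Step 2 (boryl conjugate addition on the free acid). The carboxylate may bind copper, or may coordinate the new boronate and trigger anti-elimination of the C10 lactone oxygen. The fallback masks the acid for this one operation. It sets out from 2 and comes back at 4. Treating 2 with iPr3SiCl and Et3N in CH2Cl2 at 0 °C gives the enone triisopropylsilyl ester F1. The same copper catalysis, now with only 10 mol% NaOtBu and i-PrOH as proton source, gives the boryl ketone triisopropylsilyl ester F2. NaBO3·4H2O in THF/H2O then oxidises the C–B bond and hydrolyses the silyl ester in one operation to deliver 4.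

Step 3 (C–B oxidation). The C1–B bond is anti-periplanar to the C10–O lactone bond, so a boronate ate complex could fragment to the 1(10)-ene, and 4 could suffer retro-aldol cleavage in base. The fallback avoids boron altogether. It sets out from 2 and comes back at 4. Weitz–Scheffer epoxidation of 2 (30% H2O2, Na2CO3, THF/H2O, 0 °C; hydroperoxide enters at C1 from the β face) gives the 1β,2β-epoxy ketone acid F3. Its Cα–O bond is then cleaved chemoselectively with Na[PhSeB(OEt)3] (from (PhSe)2 and NaBH4 in EtOH, AcOH, 0 °C) to give 4.

Step 4 (C3 reduction). The risk is that the 3α-epimer forms or that the alkoxide of 4 undergoes retro-aldol cleavage. The fallback replaces steric approach control by chelation control through a boron tether (Narasaka–Prasad reduction). It sets out from 4 and comes back at 5. Et2BOMe (2.2 equiv) in THF/MeOH 4:1 at −78 °C ties the 1β-oxygen to the C3 carbonyl as the bis(diethylboryl) chelate F4 (the acid is carried as its boryl ester). NaBH4 then attacks only the face opposite the chelate bridge, because only the cis-1,3-diaxial diol can stay bound to boron. Co-evaporation with MeOH releases 5.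

**Further compounds**
F1 | step 2 | enone triisopropylsilyl ester (triisopropylsilyl ester of 2) | C=C1C[C@]23C[C@@]1(O)CC[C@H]2[C@@]12OC(=O)[C@@](C)([C@H]1[C@@H]3C(=O)O[Si](C(C)C)(C(C)C)C(C)C)C(=O)C=C2
F2 | step 2 | boryl ketone triisopropylsilyl ester (triisopropylsilyl ester of 3) | C=C1C[C@]23C[C@@]1(O)CC[C@H]2[C@@]12OC(=O)[C@@](C)([C@H]1[C@@H]3C(=O)O[Si](C(C)C)(C(C)C)C(C)C)C(=O)C[C@H]2B4OC(C)(C)C(C)(C)O4
F3 | step 3 | 1β,2β-epoxy ketone acid (1β,2β-epoxy-13-hydroxy-3-oxo-16-ene 19,10-lactone 7-oic acid) | C=C1C[C@]23C[C@@]1(O)CC[C@H]2[C@@]12OC(=O)[C@@](C)([C@H]1[C@@H]3C(=O)O)C(=O)[C@H]4O[C@@H]24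
F4 | step 4 | bis(diethylboryl) chelate of 4 (1β-O-diethylboryl ether, C7 diethylboryl ester) | C=C1C[C@]23C[C@@]1(O)CC[C@H]2[C@@]12OC(=O)[C@@](C)([C@H]1[C@@H]3C(=O)OB(CC)CC)C(=O)C[C@H]2OB(CC)CC
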